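The route rests on the bond between flavanone C8 (ring A) and chain C3 of the diarylheptanoid (chain C1 = styrenyl CH, C5 = carbinol). The target is an ortho-allylphenol: the free 7-OH sits next to C8, which carries the allyl unit C3–C2=C1 (E). Both complete fragments are therefore first tied together through O7 as an aryl allyl ether (O7–C1, 1S; C2=C3 E). A thermal aromatic Claisen rearrangement then forms C8–C3, transfers the C1 oxygen stereocentre to carbon C3 (S), moves the alkene into conjugation as E and liberates the 7-OH in one operation. Flavanone C2 and chain C5 are set earlier by catalysis.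

Key step: step 10

Remark: the facial preferences of the chiral catalysts in steps 3, 6 and 8 are assigned by analogy with their behaviour on simpler enones and aldehydes; should one prove opposite, the antipodal catalyst is used. Compounds 1, 5, 8, 9 and 15 are taken as commercial. TBS = tert-butyldimethylsilyl.

Step 1
Reactants: 1 1-(2,4-dihydroxy-6-methoxyphenyl)ethanone
Product: 2 1-[4-(benzyloxy)-2-hydroxy-6-methoxyphenyl]ethanone
Conditions: BnBr (1.05 equiv), K2CO3, acetone, reflux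
Reagents that add atoms: benzyl bromide, BrCc1ccccc1
Why: Williamson etherification; the 2-OH is held in a hydrogen bond to the acetyl carbonyl, so only the free, more acidic 4-OH is alkylated.

Step 2
Reactants: 2 1-[4-(benzyloxy)-2-hydroxy-6-methoxyphenyl]ethanone
Product: 4 7-(benzyloxy)-5-methoxy-4H-chromen-4-one, via enaminone 3 (not isolated)
Conditions: Me2NCH(OMe)2, PhMe, 95 °C; then conc. HCl, CH2Cl2, 40 °C
Reagents that add atoms: N,N-dimethylformamide dimethyl acetal, COC(OC)N(C)C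
Why: Enaminone chromone synthesis: condensation at the acetyl methyl group, then acid-promoted addition of the phenol and loss of dimethylamine closes the pyranone ring.

Step 3
Reactants: 4 7-(benzyloxy)-5-methoxy-4H-chromen-4-one; 5 [4-(TBS-oxy)phenyl]boronic acid
Product: 6 (2S)-7-(benzyloxy)-2-[4-(TBS-oxy)phenyl]-5-methoxychroman-4-one
Conditions: Pd(OCOCF3)2 (5 mol %), (R)-t-BuPyOx (6 mol %), NH4PF6 (30 mol %), H2O (5 equiv), ClCH2CH2Cl, 60 °C
Reagents that add atoms: none
Why: Palladium-catalysed asymmetric conjugate addition of an arylboronic acid to a chromone (arylpalladium insertion into C2=C3, then protonolysis); the pyridine-oxazoline ligand selects the face of C2, and the (R)-ligand is expected to give 2S.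

Step 4
Reactants: 6 (2S)-7-(benzyloxy)-2-[4-(TBS-oxy)phenyl]-5-methoxychroman-4-one
Product: 7 (2S)-2-[4-(TBS-oxy)phenyl]-7-hydroxy-5-methoxychroman-4-one
Conditions: H2 (1 atm), Pd/C, EtOAc, rt
Reagents that add atoms: none
Why: Hydrogenolysis of the aryl benzyl ether; no alkene is present yet, and the aryl silyl ether, the ketone and the C2–O1 bond should survive these mild conditions.

Step 5
Reactants: 8 tert-butyl(4-iodophenoxy)dimethylsilane; 9 prop-2-en-1-ol
Product: 11 3-[4-(TBS-oxy)phenyl]propanal, via enol 10 (not isolated)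
Conditions: Pd(OAc)2 (2 mol %), Bu4NCl, NaHCO3, DMF, 40 °C
Reagents that add atoms: none
Why: Ligand-free Heck arylation of allyl alcohol; beta-hydride elimination towards the carbinol carbon gives the enol, which tautomerises to the 3-arylpropanal.

Step 6
Reactants: 11 3-[4-(TBS-oxy)phenyl]propanal
Product: 13 (3S)-1-[4-(TBS-oxy)phenyl]hex-5-yn-3-ol, via borate ester 12 (not isolated)
Conditions: allenyl-B(pin) (1.5 equiv), (R)-TRIP phosphoric acid (10 mol %), 4 Å MS, PhMe, −20 °C; aqueous work-up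
Reagents that add atoms: allenylboronic acid pinacol ester, C=C=CB1OC(C)(C)C(C)(C)O1
Why: Chiral phosphoric acid catalysed aldehyde propargylation through a closed six-membered transition state; the (R)-catalyst should direct attack to the Re face, which sets chain C5 as S.

Step 7
Reactants: 13 (3S)-1-[4-(TBS-oxy)phenyl]hex-5-yn-3-ol
Product: 14 tert-butyl{4-[(3S)-3-(TBS-oxy)hex-5-yn-1-yl]phenoxy}dimethylsilane
Conditions: TBSCl, imidazole, DMF, rt
Reagents that add atoms: tert-butyldimethylsilyl chloride, CC(C)(C)[Si](C)(C)Cl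
Why: Standard silylation of a secondary alcohol; the group must survive the organozinc step, the etherification and the thermal rearrangement.

Step 8
Reactants: 14 tert-butyl{4-[(3S)-3-(TBS-oxy)hex-5-yn-1-yl]phenoxy}dimethylsilane; 15 4-formylphenyl acetate
Product: 18 4-[(1R,2E,5S)-5-(TBS-oxy)-7-[4-(TBS-oxy)phenyl]-1-hydroxyhept-2-en-1-yl]phenyl acetate, via alkenylborane 16 (not isolated), via alkenylzinc 17 (not isolated)
Conditions: Cy2BH, PhMe, 0 °C to rt; Me2Zn, −78 °C; (+)-MIB (5 mol %), then 15, −10 °C; aq. NH4Cl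
Reagents that add atoms: none
Why: Hydroboration, boron-to-zinc exchange and amino alcohol catalysed asymmetric alkenylzinc addition to the aldehyde; syn hydroboration fixes the E alkene, (+)-3-exo-morpholinoisoborneol should direct Re-face attack to give the 1R carbinol, and the aryl acetate is inert to the organozinc.

Step 9
Reactants: 18 4-[(1R,2E,5S)-5-(TBS-oxy)-7-[4-(TBS-oxy)phenyl]-1-hydroxyhept-2-en-1-yl]phenyl acetate; 7 (2S)-2-[4-(TBS-oxy)phenyl]-7-hydroxy-5-methoxychroman-4-one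
Product: 19 4-[(1S,2E,5S)-5-(TBS-oxy)-7-[4-(TBS-oxy)phenyl]-1-{[(2S)-2-[4-(TBS-oxy)phenyl]-5-methoxy-4-oxochroman-7-yl]oxy}hept-2-en-1-yl]phenyl acetate
Conditions: PPh3, DIAD, PhMe, 0 °C; Et3N-deactivated silica
Reagents that add atoms: none
Why: Mitsunobu etherification; the acidic 7-OH (a vinylogous acid) displaces the activated carbinol by SN2 with inversion (1R to 1S), while the acetoxy group on the C1 aryl ring and the non-polar solvent disfavour ionisation and SN2′ attack.

Step 10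
Reactants: 19 4-[(1S,2E,5S)-5-(TBS-oxy)-7-[4-(TBS-oxy)phenyl]-1-{[(2S)-2-[4-(TBS-oxy)phenyl]-5-methoxy-4-oxochroman-7-yl]oxy}hept-2-en-1-yl]phenyl acetate
Product: 21 4-[(1E,3S,5S)-5-(TBS-oxy)-7-[4-(TBS-oxy)phenyl]-3-[(2S)-2-[4-(TBS-oxy)phenyl]-7-hydroxy-5-methoxy-4-oxochroman-8-yl]hept-1-en-1-yl]phenyl acetate, via ortho-dienone 20 (not isolated)
Conditions: PhNEt2, 150 °C, under argon
Reagents that add atoms: none
Why: On heating, the aryl allyl ether undergoes a concerted suprafacial [3,3]-sigmatropic shift through a six-membered chair transition state (O7–C7–C8 over C1–C2–C3) with the C1 aryl group pseudo-equatorial; the resulting ortho-dienone 20 tautomerises at once to the phenol. The closest known reaction type is the aromatic Claisen rearrangement of enantioenriched aryl sec-allyl ethers with 1,3-chirality transfer. No ring is closed; the six-membered array exists only in the transition state. The new stereocentre C3 is controlled by the C1 configuration and the E geometry of C2=C3: the C8–C3 bond forms on the face of the allyl unit from which O7 departs, so 1S,2E should give 3S and an E C1=C2 bond. The step needs C8 over C6 selectivity and an un-ionised pathway: the peri C4 carbonyl holds the 5-OMe methyl towards C6, so a C6 substituent would force that methoxy group out of the ring plane, whereas C8 is flanked by O1, whose only substituent (C2) is tied back in the pyranone ring C; the acetoxy group on the C1 aryl ring and the non-polar, weakly basic medium suppress ion-pair scrambling. Flavanone C2 and chain C5 are not involved, and the weakly basic amine cannot open ring C.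

Step 11
Reactants: 21 4-[(1E,3S,5S)-5-(TBS-oxy)-7-[4-(TBS-oxy)phenyl]-3-[(2S)-2-[4-(TBS-oxy)phenyl]-7-hydroxy-5-methoxy-4-oxochroman-8-yl]hept-1-en-1-yl]phenyl acetate
Product: 22 4-[(1E,3S,5S)-5-hydroxy-3-[(2S)-7-hydroxy-2-(4-hydroxyphenyl)-5-methoxy-4-oxochroman-8-yl]-7-(4-hydroxyphenyl)hept-1-en-1-yl]phenyl acetate
Conditions: HF·pyridine (excess), pyridine, THF, 0 °C to rt
Reagents that add atoms: none
Why: Fluoride-mediated cleavage of the two aryl and the one secondary alkyl silyl ether under buffered conditions that leave flavanone C2, the acetate and the still acetoxy-deactivated styrene untouched.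

Step 12
Reactants: 22 4-[(1E,3S,5S)-5-hydroxy-3-[(2S)-7-hydroxy-2-(4-hydroxyphenyl)-5-methoxy-4-oxochroman-8-yl]-7-(4-hydroxyphenyl)hept-1-en-1-yl]phenyl acetate
Product: 23 (2S)-7-hydroxy-8-[(1E,3S,5S)-5-hydroxy-1,7-bis(4-hydroxyphenyl)hept-1-en-3-yl]-2-(4-hydroxyphenyl)-5-methoxychroman-4-one
Conditions: NH4OAc (excess), MeOH/H2O (4:1), rt
Reagents that add atoms: none
Why: Neutral, ammonium acetate mediated methanolysis that is selective for aryl acetates; no base able to open the flavanone ring and no acid able to protonate the hydroxystyrene is present.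

Compound list
1 | 1-(2,4-dihydroxy-6-methoxyphenyl)ethanone | CC(=O)c1c(O)cc(O)cc1OC | starting material
2 | 1-[4-(benzyloxy)-2-hydroxy-6-methoxyphenyl]ethanone | CC(=O)c1c(O)cc(OCc2ccccc2)cc1OC | intermediate
3 | (E)-1-[4-(benzyloxy)-2-hydroxy-6-methoxyphenyl]-3-(dimethylamino)prop-2-en-1-one (enaminone) | CN(C)/C=C/C(=O)c1c(O)cc(OCc2ccccc2)cc1OC | intermediate
4 | 7-(benzyloxy)-5-methoxy-4H-chromen-4-one | COc1cc(OCc2ccccc2)cc2occc(=O)c12 | intermediate
5 | [4-(TBS-oxy)phenyl]boronic acid | CC(C)(C)[Si](C)(C)Oc1ccc(cc1)B(O)O | starting material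
6 | (2S)-7-(benzyloxy)-2-[4-(TBS-oxy)phenyl]-5-methoxychroman-4-one | COc1cc(OCc2ccccc2)cc2c1C(=O)C[C@@H](c1ccc(O[Si](C)(C)C(C)(C)C)cc1)O2 | intermediate
7 | (2S)-2-[4-(TBS-oxy)phenyl]-7-hydroxy-5-methoxychroman-4-one | COc1cc(O)cc2c1C(=O)C[C@@H](c1ccc(O[Si](C)(C)C(C)(C)C)cc1)O2 | intermediate
8 | tert-butyl(4-iodophenoxy)dimethylsilane | CC(C)(C)[Si](C)(C)Oc1ccc(I)cc1 | starting material
9 | prop-2-en-1-ol (allyl alcohol) | C=CCO | starting material
10 | (E)-3-[4-(TBS-oxy)phenyl]prop-1-en-1-ol (enol) | CC(C)(C)[Si](C)(C)Oc1ccc(C/C=C/O)cc1 | intermediate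
11 | 3-[4-(TBS-oxy)phenyl]propanal | CC(C)(C)[Si](C)(C)Oc1ccc(CCC=O)cc1 | intermediate
12 | 2-{[(3S)-1-[4-(TBS-oxy)phenyl]hex-5-yn-3-yl]oxy}-4,4,5,5-tetramethyl-1,3,2-dioxaborolane (borate ester) | C#CC[C@@H](OB1OC(C)(C)C(C)(C)O1)CCc1ccc(O[Si](C)(C)C(C)(C)C)cc1 | intermediate
13 | (3S)-1-[4-(TBS-oxy)phenyl]hex-5-yn-3-ol | C#CC[C@@H](O)CCc1ccc(O[Si](C)(C)C(C)(C)C)cc1 | intermediate
14 | tert-butyl{4-[(3S)-3-(TBS-oxy)hex-5-yn-1-yl]phenoxy}dimethylsilane | C#CC[C@@H](O[Si](C)(C)C(C)(C)C)CCc1ccc(O[Si](C)(C)C(C)(C)C)cc1 | intermediate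
15 | 4-formylphenyl acetate | CC(=O)Oc1ccc(C=O)cc1 | starting material
16 | dicyclohexyl[(1E,4S)-4-(TBS-oxy)-6-[4-(TBS-oxy)phenyl]hex-1-en-1-yl]borane (alkenylborane) | C1CCC(CC1)B(/C=C/C[C@@H](O[Si](C)(C)C(C)(C)C)CCc1ccc(O[Si](C)(C)C(C)(C)C)cc1)C1CCCCC1 | intermediate
17 | methyl[(1E,4S)-4-(TBS-oxy)-6-[4-(TBS-oxy)phenyl]hex-1-en-1-yl]zinc (alkenylzinc) | C[Zn]/C=C/C[C@@H](O[Si](C)(C)C(C)(C)C)CCc1ccc(O[Si](C)(C)C(C)(C)C)cc1 | intermediate
18 | 4-[(1R,2E,5S)-5-(TBS-oxy)-7-[4-(TBS-oxy)phenyl]-1-hydroxyhept-2-en-1-yl]phenyl acetate | CC(=O)Oc1ccc(cc1)[C@H](O)/C=C/C[C@@H](O[Si](C)(C)C(C)(C)C)CCc1ccc(O[Si](C)(C)C(C)(C)C)cc1 | intermediate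
19 | 4-[(1S,2E,5S)-5-(TBS-oxy)-7-[4-(TBS-oxy)phenyl]-1-{[(2S)-2-[4-(TBS-oxy)phenyl]-5-methoxy-4-oxochroman-7-yl]oxy}hept-2-en-1-yl]phenyl acetate | COc1cc(O[C@H](c2ccc(OC(C)=O)cc2)/C=C/C[C@@H](O[Si](C)(C)C(C)(C)C)CCc2ccc(O[Si](C)(C)C(C)(C)C)cc2)cc2c1C(=O)C[C@@H](c1ccc(O[Si](C)(C)C(C)(C)C)cc1)O2 | intermediate
20 | (2S,8S)-8-[(1E,3S,5S)-1-(4-acetoxyphenyl)-5-(TBS-oxy)-7-[4-(TBS-oxy)phenyl]hept-1-en-3-yl]-2-[4-(TBS-oxy)phenyl]-5-methoxy-2,3-dihydro-4H-chromene-4,7(8H)-dione (ortho-dienone) | COC1=CC(=O)[C@@H]([C@H](/C=C/c2ccc(OC(C)=O)cc2)C[C@@H](O[Si](C)(C)C(C)(C)C)CCc2ccc(O[Si](C)(C)C(C)(C)C)cc2)C2=C1C(=O)C[C@@H](c1ccc(O[Si](C)(C)C(C)(C)C)cc1)O2 | intermediate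
21 | 4-[(1E,3S,5S)-5-(TBS-oxy)-7-[4-(TBS-oxy)phenyl]-3-[(2S)-2-[4-(TBS-oxy)phenyl]-7-hydroxy-5-methoxy-4-oxochroman-8-yl]hept-1-en-1-yl]phenyl acetate | COc1cc(O)c([C@H](/C=C/c2ccc(OC(C)=O)cc2)C[C@@H](O[Si](C)(C)C(C)(C)C)CCc2ccc(O[Si](C)(C)C(C)(C)C)cc2)c2c1C(=O)C[C@@H](c1ccc(O[Si](C)(C)C(C)(C)C)cc1)O2 | intermediate
22 | 4-[(1E,3S,5S)-5-hydroxy-3-[(2S)-7-hydroxy-2-(4-hydroxyphenyl)-5-methoxy-4-oxochroman-8-yl]-7-(4-hydroxyphenyl)hept-1-en-1-yl]phenyl acetate | COc1cc(O)c([C@H](/C=C/c2ccc(OC(C)=O)cc2)C[C@@H](O)CCc2ccc(O)cc2)c2c1C(=O)C[C@@H](c1ccc(O)cc1)O2 | intermediate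
23 | (2S)-7-hydroxy-8-[(1E,3S,5S)-5-hydroxy-1,7-bis(4-hydroxyphenyl)hept-1-en-3-yl]-2-(4-hydroxyphenyl)-5-methoxychroman-4-one | COc1cc(O)c([C@H](/C=C/c2ccc(O)cc2)C[C@@H](O)CCc2ccc(O)cc2)c2c1C(=O)C[C@@H](c1ccc(O)cc1)O2 | target

Total step count: 12
Longest linear sequence: 8 steps (steps 1–4 or steps 5–8, followed by steps 9–12)

Steps most likely to fail

Step 10. What may go wrong: the allyl terminus may also migrate to C6 (insufficient discrimination between the two positions ortho to O7), and partial ionisation and recombination of the benzylic allylic ether may erode the transfer of chirality. The fallback sets out from chromone 4 and alcohol 18 and comes back at 21. It moves the rearrangement to the chromone stage, where the pyranone C2=C3 bond fixes double-bond character in C7=C8 as in 7-allyloxychromones and 7-allyloxycoumarins, and introduces C2 afterwards. Hydrogenolysis of 4 (H2, Pd/C, EtOAc, stopped at debenzylation) would give 7-hydroxy-5-methoxy-4H-chromen-4-one F1. Mitsunobu etherification of F1 with 18 (PPh3, DIAD, PhMe, 0 °C) would give the chromone 7-O-(1-arylallyl) ether F2. Thermal Claisen rearrangement (PhNEt2, 150 °C) would give the 8-substituted 7-hydroxychromone F3. Rhodium-catalysed asymmetric 1,4-addition of boronic acid 5 to F3 (Rh(acac)(C2H4)2, electron-poor MeO-BIPHEP-type bisphosphine of the antipode that gives 2S, PhMe/H2O) would then give 21.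

Step 9. What may go wrong: ionisation of the activated benzylic allylic oxyphosphonium species, with loss of configurational integrity at C1, or SN2′ attack at C3. The fallback sets out from phenol 7 and aldehyde 11 and comes back at 19. It sets the C1–O7 stereocentre by asymmetric catalysis and attaches the chain afterwards by olefin metathesis.
- Carbonate: phenol-selective acetylation of commercial (E)-4-hydroxycinnamyl alcohol (Ac2O, aq. NaOH, 0 °C) would give 4-[(E)-3-hydroxyprop-1-en-1-yl]phenyl acetate F4, and methyl chloroformate/pyridine would give its methyl carbonate F5.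
- Etherification: iridium-catalysed asymmetric allylic etherification of F5 with the lithium phenoxide of 7 ([Ir(cod)Cl]2, BINOL-derived bis(1-phenylethyl)amine phosphoramidite of the antipode that gives the S ether, THF, rt) would give the branched aryl 1-arylallyl ether F6.
- Chain partner: Brown allylation of 11 (Ipc2B(allyl) of the antipode that attacks the Re face) would give the (S)-homoallylic alcohol F7, and TBSCl/imidazole would give its silyl ether F8.
- Union: cross-metathesis of F6 with F8 (second-generation Hoveyda–Grubbs catalyst, CH2Cl2, 40 °C) should give the E ether 19.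

Step 3. What may go wrong: slow carbopalladation of the electron-rich 5,7-dioxygenated chromone with competing protodeboronation of 5, incomplete facial selectivity, or loss of the aryl silyl ether in the aqueous medium. The fallback sets out from acetophenone 2 and comes back at 6. It replaces asymmetric catalysis by the classical chalcone route and a resolution. Claisen–Schmidt condensation of 2 with 4-hydroxybenzaldehyde (KOH, EtOH, rt) would give the 2′-hydroxychalcone F9. Oxa-Michael cyclisation (NaOAc, EtOH, reflux) would give the racemic 4′-hydroxyflavanone F10. Silylation (TBSCl, imidazole, DMF) would give the racemic silyl ether F11. Preparative HPLC on a chiral stationary phase would deliver the 2S enantiomer 6.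

Further compounds
F1 | step 10 | 7-hydroxy-5-methoxy-4H-chromen-4-one | COc1cc(O)cc2occc(=O)c12
F2 | step 10 | 4-[(1S,2E,5S)-5-(TBS-oxy)-7-[4-(TBS-oxy)phenyl]-1-[(5-methoxy-4-oxo-4H-chromen-7-yl)oxy]hept-2-en-1-yl]phenyl acetate | COc1cc(O[C@H](c3ccc(OC(C)=O)cc3)/C=C/C[C@@H](O[Si](C)(C)C(C)(C)C)CCc3ccc(O[Si](C)(C)C(C)(C)C)cc3)cc2occc(=O)c12
F3 | step 10 | 4-[(1E,3S,5S)-5-(TBS-oxy)-7-[4-(TBS-oxy)phenyl]-3-(7-hydroxy-5-methoxy-4-oxo-4H-chromen-8-yl)hept-1-en-1-yl]phenyl acetate | COc1cc(O)c([C@H](/C=C/c3ccc(OC(C)=O)cc3)C[C@@H](O[Si](C)(C)C(C)(C)C)CCc3ccc(O[Si](C)(C)C(C)(C)C)cc3)c2occc(=O)c12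
F4 | step 9 | 4-[(E)-3-hydroxyprop-1-en-1-yl]phenyl acetate | CC(=O)Oc1ccc(/C=C/CO)cc1
F5 | step 9 | 4-[(E)-3-(methoxycarbonyloxy)prop-1-en-1-yl]phenyl acetate | CC(=O)Oc1ccc(/C=C/COC(=O)OC)cc1
F6 | step 9 | 4-[(1S)-1-{[(2S)-2-[4-(TBS-oxy)phenyl]-5-methoxy-4-oxochroman-7-yl]oxy}prop-2-en-1-yl]phenyl acetate | COc1cc(O[C@H](c2ccc(OC(C)=O)cc2)C=C)cc2c1C(=O)C[C@@H](c1ccc(O[Si](C)(C)C(C)(C)C)cc1)O2
F7 | step 9 | (3S)-1-[4-(TBS-oxy)phenyl]hex-5-en-3-ol | C=CC[C@@H](O)CCc1ccc(O[Si](C)(C)C(C)(C)C)cc1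
F8 | step 9 | tert-butyl{4-[(3S)-3-(TBS-oxy)hex-5-en-1-yl]phenoxy}dimethylsilane | C=CC[C@@H](O[Si](C)(C)C(C)(C)C)CCc1ccc(O[Si](C)(C)C(C)(C)C)cc1
F9 | step 3 | (E)-1-[4-(benzyloxy)-2-hydroxy-6-methoxyphenyl]-3-(4-hydroxyphenyl)prop-2-en-1-one | COc1cc(OCc2ccccc2)cc(O)c1C(=O)/C=C/c1ccc(O)cc1
F10 | step 3 | racemic 7-(benzyloxy)-2-(4-hydroxyphenyl)-5-methoxychroman-4-one | COc1cc(OCc2ccccc2)cc2c1C(=O)CC(c1ccc(O)cc1)O2
F11 | step 3 | racemic 7-(benzyloxy)-2-[4-(TBS-oxy)phenyl]-5-methoxychroman-4-one | COc1cc(OCc2ccccc2)cc2c1C(=O)CC(c1ccc(O[Si](C)(C)C(C)(C)C)cc1)O2
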